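**Retrosynthetic overview**

1. The target is a 9-oxobicyclo[3.3.1]nonane. Locants used throughout: C1 carbinol bridgehead, C2 CH2, C3 C–N, C4 CHOH, C5 CH bridgehead, C6 C–OMe, C7/C8 oxirane carbons (C8 next to C1), C9 ketone; ring A = C1-C2-C3-C4-C5-C9, ring B = C1-C9-C5-C6-C7-C8. Last cuts: the C7–C8 oxirane (hydroxyl-directed epoxidation), the amide C–N bond, and C6–OMe (allylic C–H hydroxylation next to the C7=C8 alkene, then O-methylation).
2. Key disconnection: C1–C2 and C4–C5 are cut together in a formal [3+3] Michael–aldol annulation. The whole C2–C3–C4 bridge is 2-(Boc-amino)acrolein, laid across the two α-carbons of a ring B ketone, 2-(PMB-oxy)cyclohex-3-enone.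
3. Enabling feature: the C9 ketone lies between both bridgeheads, so C1 and C5 are its α and α′ carbons. The C4 hydroxyl is β to C9 (aldol retron) and C4 is 1,5 to C9 through C1–C2–C3 (Michael retron). C1 is also oxygen-bearing and allylic to C7=C8, which makes it the first nucleophile, and Bredt's rule protects the β-oxygenated bridged ketone from elimination afterwards.
4. Ring order: ring B is bought as cyclohexane-1,2-dione (its two oxygens become C1–O and C9=O). Ring A is closed in the key step, which sets C1, C3, C4 and C5 at once (C1 by the catalyst, the others relayed). The oxirane comes last.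

Key step: step 4

Remark 1: whichever of the quinine- and quinidine-derived squaramides delivers the (1S) quaternary centre of 8 is used in step 4.
Remark 2: exo means the face of ring B turned away from the C2–C3–C4 bridge; CIP descriptors of bicyclic compounds use the locants defined above.

**Step 1**
Reactants: 1 cyclohexane-1,2-dione
Product: 2 2-[(4-methoxyphenyl)methoxy]cyclohex-2-en-1-one
Conditions: 4-methoxybenzyl chloride, K2CO3, DMF, 50 °C
Reagents that add atoms: 4-methoxybenzyl chloride, COc1ccc(CCl)cc1
Why: Williamson-type O-alkylation of the enol (diosphenol) form of the 1,2-dione should give the enol ether; no stereocentre is formed.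

**Step 2**
Reactants: 2 2-[(4-methoxyphenyl)methoxy]cyclohex-2-en-1-one
Product: 4 rac-2-[(4-methoxyphenyl)methoxy]cyclohex-3-en-1-one, via potassium dienolate 3 (not isolated)
Conditions: KOtBu (3 equiv), tBuOH/THF, 23 °C; inverse quench into cold 10% aq AcOH
Reagents that add atoms: none
Why: Base-mediated deconjugation: equilibrating γ-deprotonation gives the linear dienolate 3 and kinetic protonation at its α-carbon gives the β,γ-unsaturated ketone; the new stereocentre is racemic and is erased again in step 4.

**Step 3**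
Reactants: 5 tert-butyl N-(2-oxoethyl)carbamate
Product: 6 tert-butyl N-(3-oxoprop-1-en-2-yl)carbamate
Conditions: 37% aq CH2O, pyrrolidine (10 mol %), propionic acid (10 mol %), iPrOH, 45 °C; used at once
Reagents that add atoms: formaldehyde, C=O
Why: Organocatalytic α-methylenation of an aldehyde (Mannich condensation with formaldehyde through the pyrrolidine enamine, then elimination of the amine); no stereocentre is formed.

**Step 4**
Reactants: 4 rac-2-[(4-methoxyphenyl)methoxy]cyclohex-3-en-1-one; 6 tert-butyl N-(3-oxoprop-1-en-2-yl)carbamate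
Product: 8 tert-butyl N-[(1S,3S,4R,5R)-4-hydroxy-1-[(4-methoxyphenyl)methoxy]-9-oxobicyclo[3.3.1]non-7-en-3-yl]carbamate, via Michael adduct 7 (not isolated)
Conditions: quinine- or quinidine-derived 3,5-bis(trifluoromethyl)phenyl squaramide (10 mol %, pseudoenantiomer chosen for the required C1 configuration), CH2Cl2, 0 °C; then DBU (0.3 equiv), 0 °C, same flask
Reagents that add atoms: none
Why: Proposed new method: the quinuclidine of the catalyst removes the doubly activated α-proton of 4 (α to the ketone, allylic, oxygen-bearing; its stereocentre is erased), and the resulting ammonium dienolate, held by the squaramide next to the hydrogen-bonded acrolein 6, attacks the CH2 terminus through its oxygen-bearing α-carbon to give 7 (new C1–C2 bond), after which DBU enolises the only α-position left and an aldol addition to the aldehyde closes ring A (new C4–C5 bond). The closest known reaction types are the bifunctional Brønsted-base/hydrogen-bond catalysed α-selective Michael additions of transient dienolates of α-branched β,γ-unsaturated ketones, which create quaternary α-centres, and the classical Michael–aldol α,α′-annulation of cyclohexanones with acroleins to 2-hydroxybicyclo[3.3.1]nonan-9-ones; new is their merger on an α-alkoxy dienolate and a 2-amidoacrolein. Ring A is closed in the 6-(enolendo)-exo-trig mode through a chair transition state. C1 is set by the catalyst (enantioface of the dienolate); C5 must follow because the three-carbon bridge can only span one face of ring B; C3 equilibrates through the enolisable α-amino aldehyde and should settle with NHBoc equatorial (exo); C4 is set by the closed, hydrogen-bonded transition state that keeps the aldehyde oxygen next to the enolate oxygen, which gives the axial alcohol syn to the C9 carbonyl. The step needs α- over γ-attack of the dienolate and 1,4- over 1,2-addition to the enal: the α-carbon carries the highest charge density of the ion-paired dienolate, a γ-adduct cannot cyclise and aldolates of the enal revert, whereas the α-adduct is drained into the bicycle.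

**Step 5**
Reactants: 8 tert-butyl N-[(1S,3S,4R,5R)-4-hydroxy-1-[(4-methoxyphenyl)methoxy]-9-oxobicyclo[3.3.1]non-7-en-3-yl]carbamate
Product: 9 (1S,3S,4R,5R)-N-Boc-3-N,4-O-isopropylidene derivative of 8 (N-Boc-2,2-dimethyl-1,3-oxazolidine cis-fused across C3–C4)
Conditions: 2,2-dimethoxypropane, PPTS (cat.), toluene, 60 °C
Reagents that add atoms: 2,2-dimethoxypropane, COC(C)(C)OC
Why: Acid-catalysed transacetalisation should give the Garner-type N,O-acetonide across the cis C3–N/C4–O pair, masking N–H and the C4 hydroxyl in one step; no stereocentre is touched.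

**Step 6**
Reactants: 9 (1S,3S,4R,5R)-N-Boc-3-N,4-O-isopropylidene derivative of 8
Product: 10 (1S,3S,4R,5R,6R)-6-hydroxy derivative of 9 (C6–OH axial, on the exo face of ring B)
Conditions: SeO2 (20 mol %), TBHP (3 equiv), CH2Cl2, 23 °C
Reagents that add atoms: selenium dioxide (oxygen carrier), O=[Se]=O; tert-butyl hydroperoxide (terminal oxygen source), CC(C)(C)OO
Why: Sharpless SeO2/TBHP allylic hydroxylation (ene reaction at C8 with transfer of the exo C6–H, then [2,3]-sigmatropic shift) should put oxygen on C6, the only allylic carbon that bears hydrogen, and on the open exo face because both pericyclic events occur there.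

**Step 7**
Reactants: 10 (1S,3S,4R,5R,6R)-6-hydroxy derivative of 9
Product: 11 (1S,3S,4R,5R,6R)-6-methoxy derivative of 9
Conditions: Me3OBF4, 1,8-bis(dimethylamino)naphthalene, 4 Å MS, CH2Cl2, 0 to 23 °C
Reagents that add atoms: trimethyloxonium tetrafluoroborate, C[O+](C)C.F[B-](F)(F)F
Why: O-Methylation with Meerwein's salt and proton sponge is chosen because it never forms the C6 alkoxide, which could fragment this β-hydroxy ketone by retro-aldol; the C6 configuration is untouched.

**Step 8**
Reactants: 11 (1S,3S,4R,5R,6R)-6-methoxy derivative of 9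
Product: 12 (1S,3S,4R,5S,6R)-3-amino-1,4-dihydroxy-6-methoxybicyclo[3.3.1]non-7-en-9-one
Conditions: TFA/CH2Cl2/H2O (10:10:1), 0 to 23 °C; NaHCO3 work-up
Reagents that add atoms: none
Why: Acidolysis should cleave the Boc group, the N,O-isopropylidene and the PMB ether together, and the skeleton should survive because the C1 bridgehead cannot ionise and the bridged β-oxygenated ketone cannot eliminate.

**Step 9**
Reactants: 12 (1S,3S,4R,5S,6R)-3-amino-1,4-dihydroxy-6-methoxybicyclo[3.3.1]non-7-en-9-one; 13 (2E)-dodec-2-enoic acid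
Product: 14 (2E)-N-[(1S,3S,4R,5S,6R)-1,4-dihydroxy-6-methoxy-9-oxobicyclo[3.3.1]non-7-en-3-yl]dodec-2-enamide
Conditions: N,N'-diisopropylcarbodiimide, HOBt (cat.), CH2Cl2/DMF, 0 to 23 °C
Reagents that add atoms: none
Why: Carbodiimide/HOBt amide coupling should acylate the primary amine in preference to the hindered secondary and tertiary hydroxyls.

**Step 10**
Reactants: 14 (2E)-N-[(1S,3S,4R,5S,6R)-1,4-dihydroxy-6-methoxy-9-oxobicyclo[3.3.1]non-7-en-3-yl]dodec-2-enamide
Product: 15 (2E)-N-[(1S,3S,4R,5S,6S,7S,8S)-7,8-epoxy-1,4-dihydroxy-6-methoxy-9-oxobicyclo[3.3.1]nonan-3-yl]dodec-2-enamide (target)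
Conditions: VO(acac)2 (5 mol %), TBHP (1.5 equiv), CH2Cl2, 0 to 23 °C
Reagents that add atoms: tert-butyl hydroperoxide, CC(C)(C)OO
Why: Hydroxyl-directed epoxidation (Sharpless–Michaelson): the tertiary allylic C1–OH should deliver oxygen to the exo face of C7=C8, which is also the sterically open face, while the electron-poor enamide alkene has no directing group and should stay untouched.

**Compound list**

1 | cyclohexane-1,2-dione | O=C1CCCCC1=O | starting material
2 | 2-[(4-methoxyphenyl)methoxy]cyclohex-2-en-1-one | COc1ccc(COC2=CCCCC2=O)cc1 | intermediate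
3 | potassium 2-[(4-methoxyphenyl)methoxy]cyclohexa-1,3-dien-1-olate | [K+].[O-]C1=C(OCc2ccc(OC)cc2)C=CCC1 | intermediate (not isolated)
4 | rac-2-[(4-methoxyphenyl)methoxy]cyclohex-3-en-1-one | COc1ccc(COC2C=CCCC2=O)cc1 | intermediate
5 | tert-butyl N-(2-oxoethyl)carbamate | CC(C)(C)OC(=O)NCC=O | starting material
6 | tert-butyl N-(3-oxoprop-1-en-2-yl)carbamate | CC(C)(C)OC(=O)NC(=C)C=O | intermediate
7 | tert-butyl N-[1-[(1S)-1-[(4-methoxyphenyl)methoxy]-2-oxocyclohex-5-en-1-yl]-3-oxopropan-2-yl]carbamate (both epimers at the amino carbon) | CC(C)(C)OC(=O)NC(C=O)C[C@@]1(OCc2ccc(OC)cc2)C(=O)CCC=C1 | intermediate (not isolated)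
8 | tert-butyl N-[(1S,3S,4R,5R)-4-hydroxy-1-[(4-methoxyphenyl)methoxy]-9-oxobicyclo[3.3.1]non-7-en-3-yl]carbamate (NHBoc equatorial/exo, C4–OH axial) | CC(C)(C)OC(=O)N[C@H]1C[C@@]2(OCc3ccc(OC)cc3)C(=O)[C@@H]([C@H]1O)CC=C2 | intermediate
9 | (1S,3S,4R,5R)-N-Boc-3-N,4-O-isopropylidene derivative of 8 | CC(C)(C)OC(=O)N1[C@H]2C[C@@]3(OCc4ccc(OC)cc4)C(=O)[C@@H]([C@H]2OC1(C)C)CC=C3 | intermediate
10 | (1S,3S,4R,5R,6R)-6-hydroxy derivative of 9 (C6–OH exo, axial) | CC(C)(C)OC(=O)N1[C@H]2C[C@@]3(OCc4ccc(OC)cc4)C(=O)[C@@H]([C@H]2OC1(C)C)[C@H](O)C=C3 | intermediate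
11 | (1S,3S,4R,5R,6R)-6-methoxy derivative of 9 | CC(C)(C)OC(=O)N1[C@H]2C[C@@]3(OCc4ccc(OC)cc4)C(=O)[C@@H]([C@H]2OC1(C)C)[C@H](OC)C=C3 | intermediate
12 | (1S,3S,4R,5S,6R)-3-amino-1,4-dihydroxy-6-methoxybicyclo[3.3.1]non-7-en-9-one | N[C@H]1C[C@@]2(O)C(=O)[C@@H]([C@H]1O)[C@H](OC)C=C2 | intermediate
13 | (2E)-dodec-2-enoic acid | CCCCCCCCC/C=C/C(=O)O | starting material
14 | (2E)-N-[(1S,3S,4R,5S,6R)-1,4-dihydroxy-6-methoxy-9-oxobicyclo[3.3.1]non-7-en-3-yl]dodec-2-enamide | CCCCCCCCC/C=C/C(=O)N[C@H]1C[C@@]2(O)C(=O)[C@@H]([C@H]1O)[C@H](OC)C=C2 | intermediate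
15 | (2E)-N-[(1S,3S,4R,5S,6S,7S,8S)-7,8-epoxy-1,4-dihydroxy-6-methoxy-9-oxobicyclo[3.3.1]nonan-3-yl]dodec-2-enamide | CCCCCCCCC/C=C/C(=O)N[C@H]1C[C@@]2(O)C(=O)[C@@H]([C@H]1O)[C@H](OC)[C@@H]1O[C@@H]12 | target

**Step count and risks**

Total step count: 10. Longest linear sequence: 9 steps (steps 1, 2, 4, 5, 6, 7, 8, 9, 10, from cyclohexane-1,2-dione).

Three steps most likely to fail:

1. Step 4 (Proposed new method). What may go wrong: attack of the dienolate through its γ-carbon or 1,2-addition to the aldehyde, re-conjugation of 4 to 2 before C–C bond formation, erosion of enantioselectivity by an uncatalysed background or retro-Michael pathway, and incomplete aldol closure. Fallback with known chemistry: it sets out from 4 and 6 and gives up asymmetric induction. The two partners are joined by the classical amine-base Michael–aldol annulation (DBU, MeCN, 0 to 23 °C), which should give 8 as a racemate, that is, together with its mirror image tert-butyl N-[(1R,3R,4S,5S)-4-hydroxy-1-[(4-methoxyphenyl)methoxy]-9-oxobicyclo[3.3.1]non-7-en-3-yl]carbamate F1. The two are separated by preparative chromatography on a chiral stationary phase, and the route is rejoined at 8.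

2. Step 6. What may go wrong: a sluggish ene reaction at C8, which sits next to the quaternary C1, over-oxidation of the allylic alcohol to the enone, and oxidation at the benzylic position of the PMB ether. The fallback sets out from 9 and replaces the ene/[2,3] sequence by an epoxide-based oxygen transposition. Epoxidation (mCPBA, NaHCO3, CH2Cl2) should give the 7,8-exo-epoxide of 9 F2. Syn-β-elimination with Et2Al(NC9H18) (diethylaluminium 2,2,6,6-tetramethylpiperidide, toluene, 0 °C) can only use the C6 hydrogen and should give the (8-exo)-8-hydroxy-6-ene isomer of 10 F3. Suprafacial 1,3-transposition of this allylic alcohol with Ph3SiOReO3 (cat., Et2O, 0 °C) should move the hydroxyl from the hindered C8 to C6 on the same exo face, which rejoins the route at 10.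

3. Step 3. What may go wrong: polymerisation or hydration of the captodative acrolein 6 during methylenation or handling, and tautomerisation to the N-acyl imine. The fallback sets out from 4 as the unchanged annulation partner and swaps 6 for the known, crystalline 2-phthalimidoacrolein F4, made from commercial phthalimidoacetaldehyde under the step 3 conditions. Annulation with 4 under the step 4 conditions should give 2-[(1S,3S,4R,5R)-4-hydroxy-1-[(4-methoxyphenyl)methoxy]-9-oxobicyclo[3.3.1]non-7-en-3-yl]isoindoline-1,3-dione F5. Methylaminolysis (MeNH2, EtOH, 23 °C) should release (1S,3S,4R,5R)-3-amino-4-hydroxy-1-[(4-methoxyphenyl)methoxy]bicyclo[3.3.1]non-7-en-9-one F6. Boc2O/NaHCO3 (THF/H2O) then rejoins the route at 8.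

Further compounds
F1 | step 4 | tert-butyl N-[(1R,3R,4S,5S)-4-hydroxy-1-[(4-methoxyphenyl)methoxy]-9-oxobicyclo[3.3.1]non-7-en-3-yl]carbamate (enantiomer of 8) | CC(C)(C)OC(=O)N[C@@H]1C[C@]2(OCc3ccc(OC)cc3)C(=O)[C@H]([C@@H]1O)CC=C2
F2 | step 6 | 7,8-exo-epoxide of 9 | CC(C)(C)OC(=O)N1[C@H]2C[C@@]3(OCc4ccc(OC)cc4)C(=O)[C@@H]([C@H]2OC1(C)C)C[C@@H]1O[C@@H]13
F3 | step 6 | (8-exo)-8-hydroxy-6-ene isomer of 10 | CC(C)(C)OC(=O)N1[C@H]2C[C@@]3(OCc4ccc(OC)cc4)C(=O)[C@@H]([C@H]2OC1(C)C)C=C[C@@H]3O
F4 | step 3 | 2-phthalimidoacrolein, 2-(1,3-dioxoisoindolin-2-yl)prop-2-enal | C=C(C=O)N1C(=O)c2ccccc2C1=O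
F5 | step 3 | 2-[(1S,3S,4R,5R)-4-hydroxy-1-[(4-methoxyphenyl)methoxy]-9-oxobicyclo[3.3.1]non-7-en-3-yl]isoindoline-1,3-dione | O=C1c2ccccc2C(=O)N1[C@H]1C[C@@]2(OCc3ccc(OC)cc3)C(=O)[C@@H]([C@H]1O)CC=C2
F6 | step 3 | (1S,3S,4R,5R)-3-amino-4-hydroxy-1-[(4-methoxyphenyl)methoxy]bicyclo[3.3.1]non-7-en-9-one | N[C@H]1C[C@@]2(OCc3ccc(OC)cc3)C(=O)[C@@H]([C@H]1O)CC=C2
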